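**Retrosynthetic overview**

1. Glisoflavone 22 ⇐ protected isoflavone 20 (fluoride, then mild acid) ⇐ racemic isoflavanone 16 by dehydrogenation of C2–C3.
2. Feature: in ring C, C2 is a lone CH bonded only to O1 and C3. The O1–C2 unit is therefore a methoxy group in disguise, the constitutional twin of the C5 methoxy group, and ring A can start as a symmetric 2,6-dimethoxyaryl ketone.
3. Key disconnection C2–C3: 16 ⇐ α-aryl diazoketone 15. A rhodium carbenoid at C3 inserts into a C–H bond of either ortho methoxy group and closes ring C, the only ring that is built (rings A and B come from arenes).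
4. 15 ⇐ deoxybenzoin 14 (diazo transfer) ⇐ ring A methyl ketone 5 + ring B aryl bromide 13 (palladium-catalysed enolate arylation, bond C3–C1').
5. 5 ⇐ 3,5-dimethoxyphenol 1 (silylation, lithiation between the methoxy groups, acetylation); 13 ⇐ 3,5-dibromosalicylaldehyde 6 (Dakin oxidation, MOM protection, ortho-selective Br–Li exchange, prenylation with prenyl bromide 10).

Key step: step 8

Remark: the target has no stereocentre; 16, 18 and 19 are carried as racemates (19 also as a mixture at selenium), and species bound to a catalytic metal (organopalladium intermediates, the rhodium carbenoid) are discussed in the Why lines without a number.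

**Route**

Step 1
Reactants: 1 3,5-dimethoxyphenol
Product: 2 (3,5-dimethoxyphenoxy)triisopropylsilane
Conditions: TIPSCl, imidazole, DMF, rt
Reagents that add atoms: triisopropylsilyl chloride, CC(C)[Si](Cl)(C(C)C)C(C)C
Why: Routine silylation of a phenol (silyl ether formation); the bulky, weakly coordinating OTIPS group later keeps the base away from its own ortho positions.

Step 2
Reactants: 2 (3,5-dimethoxyphenoxy)triisopropylsilane
Product: 5 1-[2,6-dimethoxy-4-(triisopropylsilyloxy)phenyl]ethan-1-one, via aryllithium 3 (not isolated), via lithium hemiaminal adduct 4 (not isolated)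
Conditions: n-BuLi, THF, 0 °C to rt; MeC(O)N(OMe)Me, −78 to 0 °C; 1 M aq HCl, 0 °C
Reagents that add atoms: N-methoxy-N-methylacetamide, CC(=O)N(C)OC
Why: Directed ortho-metalation should take the C–H flanked by both methoxy groups (most acidic, doubly coordinated, remote from the bulky silyl ether), and the aryllithium acylates the Weinreb amide through a chelated tetrahedral adduct that releases the ketone only on quench (Weinreb ketone synthesis).

Step 3
Reactants: 6 3,5-dibromo-2-hydroxybenzaldehyde
Product: 8 3,5-dibromobenzene-1,2-diol, via aryl formate 7 (not isolated)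
Conditions: 30% aq H2O2, NaOH, H2O, 0 °C to rt; then aq HCl
Reagents that add atoms: hydrogen peroxide, OO
Why: Dakin oxidation of an ortho-hydroxybenzaldehyde: hydroperoxide adds to the aldehyde, the aryl group migrates to oxygen, and the formate is saponified in the flask, the aryl bromides being inert.

Step 4
Reactants: 8 3,5-dibromobenzene-1,2-diol
Product: 9 1,5-dibromo-2,3-bis(methoxymethoxy)benzene
Conditions: MOMCl, i-Pr2NEt, CH2Cl2, 0 °C to rt
Reagents that add atoms: chloromethyl methyl ether, COCCl
Why: Double O-alkylation of the catechol (acetal protection) gives ethers that withstand organolithiums and bases and that coordinate lithium in the next step.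

Step 5
Reactants: 9 1,5-dibromo-2,3-bis(methoxymethoxy)benzene; 10 prenyl bromide
Product: 13 5-bromo-1,2-bis(methoxymethoxy)-3-(3-methylbut-2-en-1-yl)benzene, via aryllithium 11 (not isolated), via arylcopper 12 (not isolated)
Conditions: n-BuLi (1.0 equiv), THF, −78 °C; CuBr·SMe2, −78 to −40 °C; prenyl bromide, −40 to 0 °C
Reagents that add atoms: none
Why: Bromine–lithium exchange should occur at the bromine ortho to an OMOM group (chelation and inductive stabilisation, as with 2,4-dibromoanisole), and the derived arylcopper attacks prenyl bromide at its primary carbon (copper-mediated SN2 allylation) to give the linear prenyl arene.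

Step 6
Reactants: 5 1-[2,6-dimethoxy-4-(triisopropylsilyloxy)phenyl]ethan-1-one; 13 5-bromo-1,2-bis(methoxymethoxy)-3-(3-methylbut-2-en-1-yl)benzene
Product: 14 2-[3,4-bis(methoxymethoxy)-5-(3-methylbut-2-en-1-yl)phenyl]-1-[2,6-dimethoxy-4-(triisopropylsilyloxy)phenyl]ethan-1-one
Conditions: Pd2(dba)3 (zerovalent palladium), Xantphos, K3PO4, toluene, 90 °C
Reagents that add atoms: none
Why: Palladium-catalysed α-arylation of a ketone enolate (Buchwald–Hartwig type): the methyl ketone has a single enolisable site, the aryl bromide has two free ortho positions, the weak base spares the aryl silyl ether, and the more hindered product enolate resists a second arylation.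

Step 7
Reactants: 14 2-[3,4-bis(methoxymethoxy)-5-(3-methylbut-2-en-1-yl)phenyl]-1-[2,6-dimethoxy-4-(triisopropylsilyloxy)phenyl]ethan-1-one
Product: 15 2-diazo-2-[3,4-bis(methoxymethoxy)-5-(3-methylbut-2-en-1-yl)phenyl]-1-[2,6-dimethoxy-4-(triisopropylsilyloxy)phenyl]ethan-1-one
Conditions: p-ABSA, DBU, MeCN, 0 °C to rt, dark
Reagents that add atoms: 4-acetamidobenzenesulfonyl azide, CC(=O)Nc1ccc(cc1)S(=O)(=O)N=[N+]=[N-]
Why: Regitz diazo transfer to the benzylic methylene, which is acidified by both the carbonyl group and ring B, as is usual for deoxybenzoins.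

Step 8
Reactants: 15 2-diazo-2-[3,4-bis(methoxymethoxy)-5-(3-methylbut-2-en-1-yl)phenyl]-1-[2,6-dimethoxy-4-(triisopropylsilyloxy)phenyl]ethan-1-one
Product: 16 rac-3-[3,4-bis(methoxymethoxy)-5-(3-methylbut-2-en-1-yl)phenyl]-5-methoxy-7-(triisopropylsilyloxy)chroman-4-one
Conditions: Rh2(O2CCPh3)4 (divalent rhodium, 2 mol%), dry degassed CH2Cl2, 4 Å MS, slow addition of 15 by syringe pump, rt to 40 °C
Reagents that add atoms: none
Why: Proposed new method: the divalent rhodium carboxylate attacks the diazo carbon, nitrogen is lost, and the donor–acceptor rhodium carbenoid at C3 inserts through a concerted, asynchronous three-centre transition state into a C–H bond of an ortho methoxy group, a bond activated by the adjacent oxygen lone pair. The closest known reaction types are rhodium carbenoid C–H insertions next to ether oxygen, which turn ortho-alkoxyaryl diazomethyl ketones into chroman-4-ones and 2-alkoxyaryl diazoacetates into dihydrobenzofurans; a six-membered closure onto an aryl methyl ether from a diaryl diazoketone has no close model. Ring C closes by formation of C2–C3 in a six-membered (1,6) insertion mode, and because the two methoxy groups are equivalent no choice between the ring A oxygens is required. The new stereocentre C3 forms without control, as the racemate, which is acceptable because it becomes sp2 two steps later. The selectivity needed is chemoselectivity for C–H insertion over attack of the ether oxygen (a five-membered oxonium ylide, which should revert because a methyl 1,2-shift is slow), Wolff rearrangement and carbene dimerisation; it rests on the twist of ring A out of the carbonyl plane enforced by its two ortho substituents, which holds a methoxy C–H over the carbenoid carbon, on the bulky triphenylacetate ligands, and on slow addition at high dilution. The prenyl alkene, the OMOM groups and the OTIPS group sit meta or para to the atoms involved and cannot reach the carbenoid within the molecule.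

Step 9
Reactants: 16 rac-3-[3,4-bis(methoxymethoxy)-5-(3-methylbut-2-en-1-yl)phenyl]-5-methoxy-7-(triisopropylsilyloxy)chroman-4-one
Product: 18 rac-3-[3,4-bis(methoxymethoxy)-5-(3-methylbut-2-en-1-yl)phenyl]-5-methoxy-3-(phenylselanyl)-7-(triisopropylsilyloxy)chroman-4-one, via lithium enolate 17 (not isolated)
Conditions: LiHMDS, THF, −78 °C; PhSeCl (1.0 equiv), −78 °C
Reagents that add atoms: benzeneselenenyl chloride, Cl[Se]c1ccccc1
Why: C3 is the only α-position, and at −78 °C capture of its enolate by the selenenyl chloride (enolate α-selenenylation) should outrun both addition to the prenyl alkene and β-elimination of the aryloxide; the quaternary C3 forms as the racemate.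

Step 10
Reactants: 18 rac-3-[3,4-bis(methoxymethoxy)-5-(3-methylbut-2-en-1-yl)phenyl]-5-methoxy-3-(phenylselanyl)-7-(triisopropylsilyloxy)chroman-4-one
Product: 20 3-[3,4-bis(methoxymethoxy)-5-(3-methylbut-2-en-1-yl)phenyl]-5-methoxy-7-(triisopropylsilyloxy)-4H-chromen-4-one, via selenoxide 19 (not isolated)
Conditions: NaIO4, NaHCO3, THF/MeOH/H2O, 0 °C to rt
Reagents that add atoms: none
Why: Periodate oxidises selenium without touching the trisubstituted alkene, and the selenoxide undergoes syn-elimination with a C2–H, the only β-hydrogens, to form the C2=C3 bond of the chromone and erase the C3 stereocentre (selenoxide elimination).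

Step 11
Reactants: 20 3-[3,4-bis(methoxymethoxy)-5-(3-methylbut-2-en-1-yl)phenyl]-5-methoxy-7-(triisopropylsilyloxy)-4H-chromen-4-one
Product: 21 3-[3,4-bis(methoxymethoxy)-5-(3-methylbut-2-en-1-yl)phenyl]-7-hydroxy-5-methoxy-4H-chromen-4-one
Conditions: TBAF, AcOH, THF, 0 °C
Reagents that add atoms: none
Why: Fluoride-induced cleavage of the aryl silyl ether, buffered with acetic acid so that the chromone ring is not opened by base; the MOM ethers are inert.

Step 12
Reactants: 21 3-[3,4-bis(methoxymethoxy)-5-(3-methylbut-2-en-1-yl)phenyl]-7-hydroxy-5-methoxy-4H-chromen-4-one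
Product: 22 glisoflavone, 3-[3,4-dihydroxy-5-(3-methylbut-2-en-1-yl)phenyl]-7-hydroxy-5-methoxy-4H-chromen-4-one
Conditions: HCl (about 1 M in MeOH), rt to 40 °C, stopped at full conversion
Reagents that add atoms: none
Why: Acid-catalysed acetal exchange with methanol removes both MOM ethers under dilute conditions at which the ortho-prenyl phenol should not yet cyclise to a chroman, and the aryl methyl ether stays intact.

**Compound list**

1 | 3,5-dimethoxyphenol | COc1cc(O)cc(OC)c1 | starting material
2 | (3,5-dimethoxyphenoxy)triisopropylsilane | COc1cc(O[Si](C(C)C)(C(C)C)C(C)C)cc(OC)c1 | intermediate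
3 | [2,6-dimethoxy-4-(triisopropylsilyloxy)phenyl]lithium | [Li]c1c(OC)cc(O[Si](C(C)C)(C(C)C)C(C)C)cc1OC | intermediate (not isolated)
4 | lithium 1-[2,6-dimethoxy-4-(triisopropylsilyloxy)phenyl]-1-[methoxy(methyl)amino]ethan-1-olate | [Li+].CC([O-])(N(C)OC)c1c(OC)cc(O[Si](C(C)C)(C(C)C)C(C)C)cc1OC | intermediate (not isolated)
5 | 1-[2,6-dimethoxy-4-(triisopropylsilyloxy)phenyl]ethan-1-one | CC(=O)c1c(OC)cc(O[Si](C(C)C)(C(C)C)C(C)C)cc1OC | intermediate
6 | 3,5-dibromo-2-hydroxybenzaldehyde | O=Cc1cc(Br)cc(Br)c1O | starting material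
7 | 3,5-dibromo-2-hydroxyphenyl formate | O=COc1cc(Br)cc(Br)c1O | intermediate (not isolated)
8 | 3,5-dibromobenzene-1,2-diol | Oc1cc(Br)cc(Br)c1O | intermediate
9 | 1,5-dibromo-2,3-bis(methoxymethoxy)benzene | COCOc1cc(Br)cc(Br)c1OCOC | intermediate
10 | prenyl bromide (1-bromo-3-methylbut-2-ene) | CC(C)=CCBr | starting material
11 | [5-bromo-2,3-bis(methoxymethoxy)phenyl]lithium | [Li]c1cc(Br)cc(OCOC)c1OCOC | intermediate (not isolated)
12 | [5-bromo-2,3-bis(methoxymethoxy)phenyl]copper | [Cu]c1cc(Br)cc(OCOC)c1OCOC | intermediate (not isolated)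
13 | 5-bromo-1,2-bis(methoxymethoxy)-3-(3-methylbut-2-en-1-yl)benzene | COCOc1cc(Br)cc(CC=C(C)C)c1OCOC | intermediate
14 | 2-[3,4-bis(methoxymethoxy)-5-(3-methylbut-2-en-1-yl)phenyl]-1-[2,6-dimethoxy-4-(triisopropylsilyloxy)phenyl]ethan-1-one | COc1cc(O[Si](C(C)C)(C(C)C)C(C)C)cc(OC)c1C(=O)Cc1cc(OCOC)c(OCOC)c(CC=C(C)C)c1 | intermediate
15 | 2-diazo-2-[3,4-bis(methoxymethoxy)-5-(3-methylbut-2-en-1-yl)phenyl]-1-[2,6-dimethoxy-4-(triisopropylsilyloxy)phenyl]ethan-1-one | COc1cc(O[Si](C(C)C)(C(C)C)C(C)C)cc(OC)c1C(=O)C(=[N+]=[N-])c1cc(OCOC)c(OCOC)c(CC=C(C)C)c1 | intermediate (key-step precursor)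
16 | rac-3-[3,4-bis(methoxymethoxy)-5-(3-methylbut-2-en-1-yl)phenyl]-5-methoxy-7-(triisopropylsilyloxy)chroman-4-one (racemic at C3) | COc1cc(O[Si](C(C)C)(C(C)C)C(C)C)cc2OCC(c3cc(OCOC)c(OCOC)c(CC=C(C)C)c3)C(=O)c12 | intermediate (key-step product)
17 | lithium 3-[3,4-bis(methoxymethoxy)-5-(3-methylbut-2-en-1-yl)phenyl]-5-methoxy-7-(triisopropylsilyloxy)-2H-chromen-4-olate | [Li+].COc1cc(O[Si](C(C)C)(C(C)C)C(C)C)cc2OCC(c3cc(OCOC)c(OCOC)c(CC=C(C)C)c3)=C([O-])c12 | intermediate (not isolated)
18 | rac-3-[3,4-bis(methoxymethoxy)-5-(3-methylbut-2-en-1-yl)phenyl]-5-methoxy-3-(phenylselanyl)-7-(triisopropylsilyloxy)chroman-4-one (racemic at C3) | COc1cc(O[Si](C(C)C)(C(C)C)C(C)C)cc2OCC([Se]c4ccccc4)(c3cc(OCOC)c(OCOC)c(CC=C(C)C)c3)C(=O)c12 | intermediate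
19 | 3-[3,4-bis(methoxymethoxy)-5-(3-methylbut-2-en-1-yl)phenyl]-5-methoxy-3-(phenylseleninyl)-7-(triisopropylsilyloxy)chroman-4-one (racemic, mixture at selenium) | COc1cc(O[Si](C(C)C)(C(C)C)C(C)C)cc2OCC([Se](=O)c4ccccc4)(c3cc(OCOC)c(OCOC)c(CC=C(C)C)c3)C(=O)c12 | intermediate (not isolated)
20 | 3-[3,4-bis(methoxymethoxy)-5-(3-methylbut-2-en-1-yl)phenyl]-5-methoxy-7-(triisopropylsilyloxy)-4H-chromen-4-one | COc1cc(O[Si](C(C)C)(C(C)C)C(C)C)cc2occ(-c3cc(OCOC)c(OCOC)c(CC=C(C)C)c3)c(=O)c12 | intermediate
21 | 3-[3,4-bis(methoxymethoxy)-5-(3-methylbut-2-en-1-yl)phenyl]-7-hydroxy-5-methoxy-4H-chromen-4-one | COc1cc(O)cc2occ(-c3cc(OCOC)c(OCOC)c(CC=C(C)C)c3)c(=O)c12 | intermediate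
22 | glisoflavone, 3-[3,4-dihydroxy-5-(3-methylbut-2-en-1-yl)phenyl]-7-hydroxy-5-methoxy-4H-chromen-4-one | COc1cc(O)cc2occ(-c3cc(O)c(O)c(CC=C(C)C)c3)c(=O)c12 | target

**Step count and risks**

Total step count: 12.
Longest linear sequence: 10 steps (6 to 22 through steps 3 to 12); the ring A branch from 1 is 9 steps.

Steps most likely to fail:

1. Step 8 (proposed new method). The carbenoid may be diverted before it inserts: attack of the methoxy oxygen followed by methyl shift or demethylation (five-membered instead of six-membered closure), Wolff rearrangement to a ketene, or dimerisation. Insertion into a primary C–H bond may also be too slow.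
Fallback, known chemistry (Suzuki–Miyaura route to isoflavones): it sets out from ketone 5 and bromide 13 and comes back to the route at isoflavone 20, bypassing steps 6 to 10. Ketone 5 should be mono-demethylated ortho to the carbonyl by BCl3 (CH2Cl2, −78 to 0 °C, chelation control) to give 1-[2-hydroxy-6-methoxy-4-(triisopropylsilyloxy)phenyl]ethan-1-one F1. Condensation with DMF dimethyl acetal (toluene, 90 °C) should give the enaminone (E)-3-(dimethylamino)-1-[2-hydroxy-6-methoxy-4-(triisopropylsilyloxy)phenyl]prop-2-en-1-one F2. Iodine with pyridine in CHCl3 should cyclise it to 3-iodo-5-methoxy-7-(triisopropylsilyloxy)-4H-chromen-4-one F3. Bromide 13 should undergo Miyaura borylation (B2pin2, PdCl2(dppf), KOAc, dioxane, 85 °C) to 2-[3,4-bis(methoxymethoxy)-5-(3-methylbut-2-en-1-yl)phenyl]-4,4,5,5-tetramethyl-1,3,2-dioxaborolane F4. Suzuki–Miyaura coupling of the iodochromone with the boronate (PdCl2(dppf), K3PO4, dioxane/H2O, 60 °C) should then give 20.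

2. Step 9. The C3 enolate may expel the aryloxide oxygen (β-elimination that opens ring C) before it is trapped, and the selenenyl chloride may add across the prenyl double bond.
Fallback: it sets out from isoflavanone 16 and comes back at 20, bypassing steps 9 and 10. Deprotonation with LiHMDS in the presence of TMSCl (in situ quench, THF, −78 °C), passing through enolate 17, should give the silyl enol ether {3-[3,4-bis(methoxymethoxy)-5-(3-methylbut-2-en-1-yl)phenyl]-5-methoxy-7-(triisopropylsilyloxy)-2H-chromen-4-yl}oxytrimethylsilane F5. Pd(OAc)2 (divalent palladium, MeCN, rt) should then dehydrogenate it by β-hydride elimination from C2 (Saegusa–Ito oxidation) to 20.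

3. Step 6. The twisted, hindered enolate may couple slowly, a second arylation may follow the first, and the aryl silyl ether may be lost to the base at 90 °C.
Fallback: it sets out from bromide 13 and aryllithium 3 (made from 2 as in step 2) and comes back at deoxybenzoin 14. Bromine–lithium exchange on 13 (n-BuLi, THF, −78 °C) should give [3,4-bis(methoxymethoxy)-5-(3-methylbut-2-en-1-yl)phenyl]lithium F6. Ethylene oxide with BF3·OEt2 at −78 °C should be opened to 2-[3,4-bis(methoxymethoxy)-5-(3-methylbut-2-en-1-yl)phenyl]ethan-1-ol F7. Dess–Martin oxidation (NaHCO3, CH2Cl2) should give 2-[3,4-bis(methoxymethoxy)-5-(3-methylbut-2-en-1-yl)phenyl]acetaldehyde F8. Addition of aryllithium 3 (THF, −78 °C, anhydrous CeCl3 to hold back enolisation) should give the carbinol rac-2-[3,4-bis(methoxymethoxy)-5-(3-methylbut-2-en-1-yl)phenyl]-1-[2,6-dimethoxy-4-(triisopropylsilyloxy)phenyl]ethan-1-ol F9. A second Dess–Martin oxidation should give 14.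

**Further compounds**

F1 | step 8 | 1-[2-hydroxy-6-methoxy-4-(triisopropylsilyloxy)phenyl]ethan-1-one | CC(=O)c1c(O)cc(O[Si](C(C)C)(C(C)C)C(C)C)cc1OC
F2 | step 8 | (E)-3-(dimethylamino)-1-[2-hydroxy-6-methoxy-4-(triisopropylsilyloxy)phenyl]prop-2-en-1-one | CN(C)/C=C/C(=O)c1c(O)cc(O[Si](C(C)C)(C(C)C)C(C)C)cc1OC
F3 | step 8 | 3-iodo-5-methoxy-7-(triisopropylsilyloxy)-4H-chromen-4-one | COc1cc(O[Si](C(C)C)(C(C)C)C(C)C)cc2occ(I)c(=O)c12
F4 | step 8 | 2-[3,4-bis(methoxymethoxy)-5-(3-methylbut-2-en-1-yl)phenyl]-4,4,5,5-tetramethyl-1,3,2-dioxaborolane | COCOc1cc(B2OC(C)(C)C(C)(C)O2)cc(CC=C(C)C)c1OCOC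
F5 | step 9 | {3-[3,4-bis(methoxymethoxy)-5-(3-methylbut-2-en-1-yl)phenyl]-5-methoxy-7-(triisopropylsilyloxy)-2H-chromen-4-yl}oxytrimethylsilane | COc1cc(O[Si](C(C)C)(C(C)C)C(C)C)cc2OCC(c3cc(OCOC)c(OCOC)c(CC=C(C)C)c3)=C(O[Si](C)(C)C)c12
F6 | step 6 | [3,4-bis(methoxymethoxy)-5-(3-methylbut-2-en-1-yl)phenyl]lithium | [Li]c1cc(OCOC)c(OCOC)c(CC=C(C)C)c1
F7 | step 6 | 2-[3,4-bis(methoxymethoxy)-5-(3-methylbut-2-en-1-yl)phenyl]ethan-1-ol | COCOc1cc(CCO)cc(CC=C(C)C)c1OCOC
F8 | step 6 | 2-[3,4-bis(methoxymethoxy)-5-(3-methylbut-2-en-1-yl)phenyl]acetaldehyde | COCOc1cc(CC=O)cc(CC=C(C)C)c1OCOC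
F9 | step 6 | rac-2-[3,4-bis(methoxymethoxy)-5-(3-methylbut-2-en-1-yl)phenyl]-1-[2,6-dimethoxy-4-(triisopropylsilyloxy)phenyl]ethan-1-ol | COc1cc(O[Si](C(C)C)(C(C)C)C(C)C)cc(OC)c1C(O)Cc1cc(OCOC)c(OCOC)c(CC=C(C)C)c1
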